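## Retrosynthetic overview

1. C12–C13 is cut last: C13, the carbinol carbon, is used as a configurationally defined α-oxygenated carbanion (lithiated (S)-but-3-en-2-yl carbamate) and joined to a C12 pinacol boronate by 1,2-metallate shift; C–B oxidation then sets (13R).
2. The 6α-butanoate comes from the 6β-allylic alcohol by Mitsunobu inversion; C12–B comes from C12–Br and the primary alcohol.
3. The 6β,12-diol comes from the 7-en-6-one ester, the enone from allylic oxidation of the Δ7 ester, and the Δ7 ester from (+)-sclareolide.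
4. No ring is formed: rings A and B, with C5, C9 and C10, come intact from (+)-sclareolide.

Numbering: labdane numbering is kept throughout (C17 = methyl on C8, C18/C19 = methyls on C4, C20 = methyl on C10); β is the face of the C10 methyl, α the opposite face.

Assumption: the lithiated allylic carbamate is taken to capture the pinacol boronate at the carbinol carbon with retention, as established for secondary benzylic and γ-substituted allylic carbamates.

## Route

Step 1
Reactants: 1 (+)-sclareolide
Product: 3 methyl 13,14,15,16-tetranorlabd-7-en-12-oate (5α-H, 9α-H, 10β-CH3), via tetranorlabd-7-en-12-oic acid 2 (not isolated)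
Conditions: conc. H2SO4 (cat.), MeOH, rt → 45 °C; AgNO3–SiO2 chromatography
Reagents that add atoms: methanol, CO
Why: Acid-catalysed alkyl–oxygen cleavage of the tertiary lactone gives the C8 cation, E1 loss of the axial 7α-H gives the trisubstituted Δ7 alkene and Fischer esterification traps acid 2 as 3, the Δ8(17) and Δ8(9) isomers being removed on AgNO3–SiO2; no stereocentre is made and C5, C9 and C10 are untouched.

Step 2
Reactants: 3 methyl 13,14,15,16-tetranorlabd-7-en-12-oate
Product: 4 methyl 6-oxo-13,14,15,16-tetranorlabd-7-en-12-oate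
Conditions: CrO3, 3,5-dimethylpyrazole, CH2Cl2, −20 °C
Reagents that add atoms: chromium trioxide, O=[Cr](=O)=O
Why: Allylic oxidation by the CrO3–3,5-dimethylpyrazole complex (hexavalent chromium) takes the C6 methylene next to the CH end of the trisubstituted alkene to the conjugated 7-en-6-one, as with Δ7 sterols and 1-methylcyclohexenes; no new stereocentre is made and the trans ring fusion at C5 is the stable one next to the ketone.

Step 3
Reactants: 4 methyl 6-oxo-13,14,15,16-tetranorlabd-7-en-12-oate
Product: 5 13,14,15,16-tetranorlabd-7-ene-6β,12-diol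
Conditions: LiAlH4, Et2O, −40 → 0 °C
Reagents that add atoms: none
Why: Hydride reduction takes the ester to the primary alcohol and the enone 1,2 to the allylic alcohol, with hydride arriving on the α face of C6 because the β face is screened by the syn-axial C10 and C4β methyl groups, which sets the 6β (axial) alcohol.

Step 4
Reactants: 5 13,14,15,16-tetranorlabd-7-ene-6β,12-diol
Product: 6 12-bromo-13,14,15,16-tetranorlabd-7-en-6β-ol
Conditions: CBr4 (1.05 equiv), PPh3 (1.05 equiv), CH2Cl2, 0 °C
Reagents that add atoms: carbon tetrabromide, BrC(Br)(Br)Br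
Why: The Appel reaction brominates the unhindered primary C12 hydroxyl in preference to the axial 6β-hydroxyl, which is flanked by two syn-axial methyl groups; no stereocentre changes.

Step 5
Reactants: 6 12-bromo-13,14,15,16-tetranorlabd-7-en-6β-ol
Product: 7 12-(4,4,5,5-tetramethyl-1,3,2-dioxaborolan-2-yl)-13,14,15,16-tetranorlabd-7-en-6β-ol
Conditions: Pd2(dba)3 (2 mol%), t-Bu2MeP·HBF4 (8 mol%), B2pin2, K3PO4, t-BuOH/H2O, 60 °C
Reagents that add atoms: bis(pinacolato)diboron, CC1(C)OB(OC1(C)C)B1OC(C)(C)C(C)(C)O1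
Why: Palladium-catalysed Miyaura-type borylation of a primary alkyl bromide (zerovalent palladium, SN2-type oxidative addition, transmetalation faster than β-hydride elimination) avoids a free C12 radical and tolerates the free secondary alcohol and the alkene; no stereocentre changes.

Step 6
Reactants: 7 12-(4,4,5,5-tetramethyl-1,3,2-dioxaborolan-2-yl)-13,14,15,16-tetranorlabd-7-en-6β-ol
Product: 8 12-(4,4,5,5-tetramethyl-1,3,2-dioxaborolan-2-yl)-13,14,15,16-tetranorlabd-7-en-6α-yl butanoate
Conditions: PrCO2H, PPh3, DIAD, toluene, 0 °C → rt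
Reagents that add atoms: butanoic acid, CCCC(=O)O
Why: In the Mitsunobu reaction the 6β-oxyphosphonium is displaced by butanoate in an SN2 step from the open α face, which inverts C6 to the equatorial 6α ester of the target, while the boronate is inert.

Step 7
Reactants: 9 (S)-but-3-en-2-ol
Product: 10 (S)-but-3-en-2-yl N,N-diisopropylcarbamate
Conditions: NaH, THF, 0 °C; i-Pr2NCOCl, 0 °C → reflux
Reagents that add atoms: N,N-diisopropylcarbamoyl chloride, CC(C)N(C(C)C)C(Cl)=O
Why: O-Carbamoylation of the sodium alkoxide (acyl substitution) does not break the C–O bond, so the (S) centre is kept, and it installs the group that directs lithiation and later leaves.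

Step 8
Reactants: 8 12-(4,4,5,5-tetramethyl-1,3,2-dioxaborolan-2-yl)-13,14,15,16-tetranorlabd-7-en-6α-yl butanoate; 10 (S)-but-3-en-2-yl N,N-diisopropylcarbamate
Product: 14 (5S,6S,9S,10R,13R)-13-hydroxylabda-7,14-dien-6-yl butanoate (target), via lithiated carbamate 11 (not isolated), via lithium boronate complex 12 (not isolated), via tertiary allylic boronic ester 13 (not isolated)
Conditions: 10 (1.1 equiv), s-BuLi (1.05 equiv), TMEDA, Et2O, −78 °C, 15 min; 8 (1.0 equiv), −78 °C, 1 h, then → rt; NaBO3·4H2O, THF/H2O, rt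
Reagents that add atoms: sodium perborate tetrahydrate, [Na+].[Na+].O[B-]1(O)OO[B-](O)(O)OO1 (gives the hydroxyl oxygen); sec-butyllithium, CCC(C)[Li] (lithium is carried only by 11 and 12)
Why: In this Hoppe–Aggarwal lithiation–borylation, s-BuLi/TMEDA removes the carbinol proton of 10 with retention to give 11, so C13 (a carbonyl-level carbon, normally the electrophile) reacts as a carbanion with the organoboron carbon C12; boronate 8 is captured at C13 with retention (12), the stereospecific 1,2-shift of C12 from boron to C13 anti to the leaving carbamate forms the C12–C13 bond (13), and C–B oxidation with retention turns (S)-10 into the (13R) tertiary allylic alcohol.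

## Compound list

1 | (+)-sclareolide, (3aR,5aS,9aS,9bR)-3a,6,6,9a-tetramethyldecahydronaphtho[2,1-b]furan-2(1H)-one | C[C@]12CCCC([C@@H]1CC[C@@]3([C@@H]2CC(=O)O3)C)(C)C | starting material
2 | 13,14,15,16-tetranorlabd-7-en-12-oic acid (5α-H, 9α-H, 10β-CH3) | OC(=O)C[C@H]1C(C)=CC[C@H]2C(C)(C)CCC[C@]12C | intermediate
3 | methyl 13,14,15,16-tetranorlabd-7-en-12-oate | COC(=O)C[C@H]1C(C)=CC[C@H]2C(C)(C)CCC[C@]12C | intermediate
4 | methyl 6-oxo-13,14,15,16-tetranorlabd-7-en-12-oate | COC(=O)C[C@H]1C(C)=CC(=O)[C@H]2C(C)(C)CCC[C@]12C | intermediate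
5 | 13,14,15,16-tetranorlabd-7-ene-6β,12-diol | OCC[C@H]1C(C)=C[C@@H](O)[C@H]2C(C)(C)CCC[C@]12C | intermediate
6 | 12-bromo-13,14,15,16-tetranorlabd-7-en-6β-ol | BrCC[C@H]1C(C)=C[C@@H](O)[C@H]2C(C)(C)CCC[C@]12C | intermediate
7 | 12-(4,4,5,5-tetramethyl-1,3,2-dioxaborolan-2-yl)-13,14,15,16-tetranorlabd-7-en-6β-ol | CC1(C)OB(CC[C@H]2C(C)=C[C@@H](O)[C@H]3C(C)(C)CCC[C@]23C)OC1(C)C | intermediate
8 | 12-(4,4,5,5-tetramethyl-1,3,2-dioxaborolan-2-yl)-13,14,15,16-tetranorlabd-7-en-6α-yl butanoate | CC1(C)OB(CC[C@H]2C(C)=C[C@H](OC(=O)CCC)[C@H]3C(C)(C)CCC[C@]23C)OC1(C)C | intermediate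
9 | (S)-but-3-en-2-ol | C=C[C@H](C)O | starting material
10 | (S)-but-3-en-2-yl N,N-diisopropylcarbamate | C=C[C@H](C)OC(=O)N(C(C)C)C(C)C | intermediate
11 | α-lithiated carbamate (Li in place of the carbinol H of 10, configuration retained) | C=C[C@]([Li])(C)OC(=O)N(C(C)C)C(C)C | intermediate
12 | lithium boronate complex (boron bound to C13 in place of Li, to C12 of 8 and to pinacol) | C=C[C@](C)(OC(=O)N(C(C)C)C(C)C)[B-]1(CC[C@H]2C(C)=C[C@H](OC(=O)CCC)[C@H]3C(C)(C)CCC[C@]23C)OC(C)(C)C(C)(C)O1.[Li+] | intermediate
13 | 13-(4,4,5,5-tetramethyl-1,3,2-dioxaborolan-2-yl)labda-7,14-dien-6α-yl butanoate (boron where the 13-OH of 14 will stand) | C=C[C@@](C)(CC[C@H]1C(C)=C[C@H](OC(=O)CCC)[C@H]2C(C)(C)CCC[C@]12C)B1OC(C)(C)C(C)(C)O1 | intermediate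
14 | (5S,6S,9S,10R,13R)-13-hydroxylabda-7,14-dien-6-yl butanoate (6α-butanoyloxy, 13R) | C=C[C@](C)(O)CC[C@H]1C(C)=C[C@H](OC(=O)CCC)[C@H]2C(C)(C)CCC[C@]12C | target

## Step count and weak points

Total steps: 8. Longest linear sequence: 7 (steps 1–6 and 8, from (+)-sclareolide); step 7 is the one-step side branch.

The three steps most likely to fail:

Step 8. The allyl anion 11 is ambident and has an unsubstituted far terminus, so borylation may go to that terminus instead of C13. Anion 11 may also lose configuration before capture, and it may attack the butanoate of 8. The fallback sets out from 8 and comes back at 14. It replaces the allyl carbenoid by a propargyl one whose far terminus is blocked by silicon and makes the vinyl group afterwards. Commercial (S)-4-(trimethylsilyl)but-3-yn-2-ol is carbamoylated (NaH, i-Pr2NCOCl, THF) to (S)-4-(trimethylsilyl)but-3-yn-2-yl N,N-diisopropylcarbamate F1. F1 is lithiated (s-BuLi, TMEDA, Et2O, −78 °C) and borylated with 8; the 1,2-shift gives 13-(pinacolatoboryl)-15-(trimethylsilyl)labd-7-en-14-yn-6α-yl butanoate F2. F2 is oxidised in the same flask (NaBO3·4H2O) to (13R)-13-hydroxy-15-(trimethylsilyl)labd-7-en-14-yn-6α-yl butanoate F3. C-Desilylation (TBAF/AcOH, THF, 0 °C) gives (13R)-13-hydroxylabd-7-en-14-yn-6α-yl butanoate F4. Lindlar semihydrogenation (Pd/CaCO3 poisoned with Pb(OAc)2, quinoline, H2, EtOAc) gives 14.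

Step 6. The 6β-hydroxyl is very hindered and its leaving group is anti-periplanar to H5α, so slow activation and E2 loss to the 5,7-diene can outrun the SN2 step. The fallback sets out from 7 and comes back at 8. It gives up the concerted displacement for ionisation. Alcohol 7 is converted (CCl3CN, DBU, CH2Cl2, 0 °C) into 12-(pinacolatoboryl)-13,14,15,16-tetranorlabd-7-en-6β-yl 2,2,2-trichloroacetimidate F5. With butanoic acid in toluene at rt, F5 is protonated and ionises to the C6–C8 allyl cation paired with butanoate. Capture at C6 from the open α face, which also gives the thermodynamically preferred equatorial ester, leads to 8.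

Step 1. The C8 cation can lose a proton towards C7, C17 or C9, so the Δ7 ester may be only about half of an isomer mixture and the separation is tedious. The fallback sets out from 1 and comes back at 3. It builds the alkene position in two controlled moves. Lactone 1 is opened (KOH, aq. MeOH; then MeI, DMF) to methyl 8α-hydroxy-13,14,15,16-tetranorlabdan-12-oate F6. SOCl2/pyridine in CH2Cl2 at −78 °C eliminates through the C17 methyl, the only hydrogens anti-periplanar to the equatorial leaving group, and gives methyl 13,14,15,16-tetranorlabd-8(17)-en-12-oate F7. Cobalt-hydride hydrogen-atom-transfer isomerisation (Co(salen)Cl, trivalent cobalt, 3 mol%, PhSiH3, benzene, rt) moves the double bond one position, towards the less hindered C7 side, and gives 3.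

## Further compounds

F1 | step 8 | (S)-4-(trimethylsilyl)but-3-yn-2-yl N,N-diisopropylcarbamate | C[Si](C)(C)C#C[C@H](C)OC(=O)N(C(C)C)C(C)C
F2 | step 8 | 13-(4,4,5,5-tetramethyl-1,3,2-dioxaborolan-2-yl)-15-(trimethylsilyl)labd-7-en-14-yn-6α-yl butanoate | C[Si](C)(C)C#C[C@@](C)(CC[C@H]1C(C)=C[C@H](OC(=O)CCC)[C@H]2C(C)(C)CCC[C@]12C)B1OC(C)(C)C(C)(C)O1
F3 | step 8 | (13R)-13-hydroxy-15-(trimethylsilyl)labd-7-en-14-yn-6α-yl butanoate | C[Si](C)(C)C#C[C@](C)(O)CC[C@H]1C(C)=C[C@H](OC(=O)CCC)[C@H]2C(C)(C)CCC[C@]12C
F4 | step 8 | (13R)-13-hydroxylabd-7-en-14-yn-6α-yl butanoate | C#C[C@](C)(O)CC[C@H]1C(C)=C[C@H](OC(=O)CCC)[C@H]2C(C)(C)CCC[C@]12C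
F5 | step 6 | 12-(4,4,5,5-tetramethyl-1,3,2-dioxaborolan-2-yl)-13,14,15,16-tetranorlabd-7-en-6β-yl 2,2,2-trichloroacetimidate | CC1(C)OB(CC[C@H]2C(C)=C[C@@H](OC(=N)C(Cl)(Cl)Cl)[C@H]3C(C)(C)CCC[C@]23C)OC1(C)C
F6 | step 1 | methyl 8α-hydroxy-13,14,15,16-tetranorlabdan-12-oate | COC(=O)C[C@H]1[C@](C)(O)CC[C@H]2C(C)(C)CCC[C@]12C
F7 | step 1 | methyl 13,14,15,16-tetranorlabd-8(17)-en-12-oate | COC(=O)C[C@H]1C(=C)CC[C@H]2C(C)(C)CCC[C@]12C
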